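## Retrosynthetic overview

1. Tenellic acid B ⇐ global unmasking (benzyl ether, benzyl ester, dioxolane) of a fully protected diaryl ether that already carries the (S)-carbinol.
2. Carbinol C–C bond ⇐ reagent-controlled asymmetric 2-methylallylation (Brown allylboration) of a ring-A aryl aldehyde, then alkene hydrogenation to the isobutyl chain.
3. Diaryl ether C–O bond ⇐ SNAr of a 2,6-disubstituted ring-B phenol on a ring-A aryl fluoride activated by a para-formyl and an ortho-ester group.
4. Ring-A piece ⇐ 4-fluoro-2-methoxybenzaldehyde by directed ortho-metalation/carboxylation; ring-B piece ⇐ creosol by ortho-formylation, O-demethylation, selective O-benzylation and acetalisation.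
5. Ring order: both benzene rings are bought intact and no carbocycle is built; the only rings formed are temporary dioxolanes (ring-A piece first, ring-B piece second), and both are opened again.

Assumption: paraformaldehyde is written as its monomer unit, and the alcohol from the reagent-controlled methallylation (expected ≥ 90% ee) is polished to a single enantiomer by recrystallisation or preparative chiral HPLC at compound 23 if the measured ee requires it.

## Route

Step 1
Reactants: 1 4-fluoro-2-methoxybenzaldehyde; 2 ethylene glycol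
Product: 3 2-(4-fluoro-2-methoxyphenyl)-1,3-dioxolane
Conditions: p-TsOH·H2O (2 mol %), toluene, reflux, Dean–Stark
Reagents that add atoms: ethylene glycol, OCCO
Why: Acid-catalysed acetalisation with azeotropic removal of water masks the aldehyde so that the arene tolerates the organolithium step.

Step 2
Reactants: 3 2-(4-fluoro-2-methoxyphenyl)-1,3-dioxolane; 4 carbon dioxide
Product: 7 6-fluoro-3-formyl-2-methoxybenzoic acid, via aryllithium 5 (not isolated), via lithium carboxylate 6 (not isolated)
Conditions: n-BuLi (1.15 equiv), THF, −78 °C; CO2 (g), −78 → 0 °C; 2 M HCl, THF, rt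
Reagents that add atoms: carbon dioxide, O=C=O; water, O
Why: Directed ortho-metalation takes place only at the C–H flanked by OMe and F (cooperative directors, held at −78 °C to avoid benzyne), the aryllithium is carboxylated, and the acidic work-up hydrolyses the dioxolane.

Step 3
Reactants: 7 6-fluoro-3-formyl-2-methoxybenzoic acid; 8 benzyl bromide
Product: 9 benzyl 6-fluoro-3-formyl-2-methoxybenzoate
Conditions: KHCO3 (1.5 equiv), DMF, rt
Reagents that add atoms: benzyl bromide, BrCc1ccccc1
Why: SN2 O-alkylation of the carboxylate is insensitive to the 2,6-disubstitution and installs an ester that can later be removed by hydrogenolysis, not by hydrolysis.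

Step 4
Reactants: 10 2-methoxy-4-methylphenol (creosol); 11 paraformaldehyde
Product: 13 2-hydroxy-3-methoxy-5-methylbenzaldehyde, via hydroxymethylphenol 12 (not isolated)
Conditions: MgCl2 (1.5 equiv), Et3N (3.75 equiv), (CH2O)n (6.8 equiv), MeCN, reflux; 1 M HCl work-up
Reagents that add atoms: paraformaldehyde (formaldehyde unit), C=O
Why: Casnati–Skattebøl ortho-formylation (magnesium phenoxide hydroxymethylation, then Oppenauer-type hydride transfer to a second formaldehyde) is strictly ortho-selective, and only one ortho position is free because the para position carries the methyl group.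

Step 5
Reactants: 13 2-hydroxy-3-methoxy-5-methylbenzaldehyde
Product: 15 2,3-dihydroxy-5-methylbenzaldehyde, via cyclic bromoboronate 14 (not isolated)
Conditions: BBr3 (1 M in CH2Cl2, 2.2 equiv), CH2Cl2, −78 °C → rt; H2O, 0 °C
Reagents that add atoms: none
Why: BBr3 ether cleavage (bromide SN2 at the O-methyl of the boron-complexed aryl ether) gives the catechol, and the aldehyde is inert under these conditions as in the o-vanillin precedent.

Step 6
Reactants: 15 2,3-dihydroxy-5-methylbenzaldehyde; 8 benzyl bromide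
Product: 17 3-(benzyloxy)-2-hydroxy-5-methylbenzaldehyde, via disodium catecholate 16 (not isolated)
Conditions: NaH (2.2 equiv), DMSO, rt; BnBr (1.0 equiv), rt; 1 M HCl work-up
Reagents that add atoms: benzyl bromide, BrCc1ccccc1
Why: Regioselective Williamson etherification of the dianion, in which the 2-oxide is chelated and conjugated to the formyl group, so the more nucleophilic 3-oxide takes the single equivalent of benzyl bromide.

Step 7
Reactants: 17 3-(benzyloxy)-2-hydroxy-5-methylbenzaldehyde; 2 ethylene glycol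
Product: 18 2-(benzyloxy)-6-(1,3-dioxolan-2-yl)-4-methylphenol
Conditions: ethylene glycol (5 equiv), p-TsOH·H2O (2 mol %), toluene, reflux, Dean–Stark; Et3N quench, Et3N-deactivated silica
Reagents that add atoms: ethylene glycol, OCCO
Why: Acid-catalysed acetalisation masks the ring-B aldehyde so that only one free aldehyde is present in the later C–C bond-forming step.

Step 8
Reactants: 9 benzyl 6-fluoro-3-formyl-2-methoxybenzoate; 18 2-(benzyloxy)-6-(1,3-dioxolan-2-yl)-4-methylphenol
Product: 19 benzyl 6-[2-(benzyloxy)-6-(1,3-dioxolan-2-yl)-4-methylphenoxy]-3-formyl-2-methoxybenzoate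
Conditions: K2CO3 (1.5 equiv), DMF, 60 °C, N2
Reagents that add atoms: none
Why: SNAr through a Meisenheimer adduct is fast because the fluoride is activated by both the para-formyl and the ortho-ester group, which lets even the hindered phenoxide react under mild base that leaves acetal and esters untouched.

Step 9
Reactants: 19 benzyl 6-[2-(benzyloxy)-6-(1,3-dioxolan-2-yl)-4-methylphenoxy]-3-formyl-2-methoxybenzoate; 20 2-methylallylmagnesium chloride
Product: 22 benzyl 6-[2-(benzyloxy)-6-(1,3-dioxolan-2-yl)-4-methylphenoxy]-3-[(1S)-1-hydroxy-3-methylbut-3-en-1-yl]-2-methoxybenzoate, via borinate ester 21 (not isolated)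
Conditions: (−)-Ipc2BOMe [from (+)-α-pinene, 1.5 equiv], 20 (1.4 equiv), Et2O, −78 °C → rt; then 19, Et2O/THF, −78 °C; 3 M NaOH, 30% H2O2, 0 °C → rt
Reagents that add atoms: 2-methylallylmagnesium chloride, CC(=C)C[Mg]Cl, transferred as (−)-B-(2-methylallyl)diisopinocampheylborane made in the flask, CC(=C)CB([C@@H]1C[C@@H]2C[C@H]([C@H]1C)C2(C)C)[C@@H]1C[C@@H]2C[C@H]([C@H]1C)C2(C)C
Why: Brown asymmetric allylboration (carbonyl methallylation) through a closed chair transition state, in which the (+)-α-pinene-derived reagent delivers the methallyl group to the Si face of the aryl aldehyde (as in PhCHO → (S)-1-phenylbut-3-en-1-ol) and so sets the (S)-carbinol while ester and acetal stay inert at −78 °C.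

Step 10
Reactants: 22 benzyl 6-[2-(benzyloxy)-6-(1,3-dioxolan-2-yl)-4-methylphenoxy]-3-[(1S)-1-hydroxy-3-methylbut-3-en-1-yl]-2-methoxybenzoate
Product: 23 benzyl 6-[2-(benzyloxy)-6-(1,3-dioxolan-2-yl)-4-methylphenoxy]-3-[(1S)-1-hydroxy-3-methylbutyl]-2-methoxybenzoate
Conditions: H2 (1 atm), RhCl(PPh3)3 (10 mol %), toluene/EtOH 1:1, rt
Reagents that add atoms: none
Why: Homogeneous hydrogenation with Wilkinson's catalyst saturates the 1,1-disubstituted alkene without double-bond migration and without hydrogenolysis of the benzyl groups or the benzylic C–O bond, so the stereocentre is untouched.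

Step 11
Reactants: 23 benzyl 6-[2-(benzyloxy)-6-(1,3-dioxolan-2-yl)-4-methylphenoxy]-3-[(1S)-1-hydroxy-3-methylbutyl]-2-methoxybenzoate
Product: 25 tenellic acid B, via dioxolane acid 24 (not isolated)
Conditions: H2 (1 atm), dry 10% Pd/C, EtOAc, rt, monitored; filter through Celite; then 1 M HCl/THF 1:4, 0 °C → rt
Reagents that add atoms: water, O
Why: Pd-catalysed hydrogenolysis cleaves the aryl benzyl ether and the benzyl ester under neutral conditions far faster than the unactivated secondary benzylic alcohol, and dilute-acid acetal hydrolysis then frees the aldehyde under conditions too mild to ionise the carbinol on the acid-bearing ring.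

## Compound list

1 | 4-fluoro-2-methoxybenzaldehyde | COc1cc(F)ccc1C=O | starting material
2 | ethylene glycol | OCCO | starting material
3 | 2-(4-fluoro-2-methoxyphenyl)-1,3-dioxolane | COc1cc(F)ccc1C1OCCO1 | intermediate
4 | carbon dioxide | O=C=O | starting material
5 | [3-(1,3-dioxolan-2-yl)-6-fluoro-2-methoxyphenyl]lithium | COc1c([Li])c(F)ccc1C1OCCO1 | intermediate
6 | lithium 3-(1,3-dioxolan-2-yl)-6-fluoro-2-methoxybenzoate | COc1c(C(=O)[O-])c(F)ccc1C1OCCO1.[Li+] | intermediate
7 | 6-fluoro-3-formyl-2-methoxybenzoic acid | COc1c(C=O)ccc(F)c1C(=O)O | intermediate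
8 | benzyl bromide | BrCc1ccccc1 | starting material
9 | benzyl 6-fluoro-3-formyl-2-methoxybenzoate | COc1c(C=O)ccc(F)c1C(=O)OCc1ccccc1 | intermediate
10 | 2-methoxy-4-methylphenol (creosol) | COc1cc(C)ccc1O | starting material
11 | paraformaldehyde (formaldehyde unit) | C=O | starting material
12 | 2-(hydroxymethyl)-6-methoxy-4-methylphenol (present as its magnesium phenoxide) | COc1cc(C)cc(CO)c1O | intermediate
13 | 2-hydroxy-3-methoxy-5-methylbenzaldehyde | COc1cc(C)cc(C=O)c1O | intermediate
14 | 2-bromo-6-methyl-1,3,2-benzodioxaborole-4-carbaldehyde | Cc1cc(C=O)c2OB(Br)Oc2c1 | intermediate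
15 | 2,3-dihydroxy-5-methylbenzaldehyde | Cc1cc(O)c(O)c(C=O)c1 | intermediate
16 | disodium 3-formyl-5-methylbenzene-1,2-diolate | Cc1cc([O-])c([O-])c(C=O)c1.[Na+].[Na+] | intermediate
17 | 3-(benzyloxy)-2-hydroxy-5-methylbenzaldehyde | Cc1cc(OCc2ccccc2)c(O)c(C=O)c1 | intermediate
18 | 2-(benzyloxy)-6-(1,3-dioxolan-2-yl)-4-methylphenol | Cc1cc(OCc2ccccc2)c(O)c(C2OCCO2)c1 | intermediate
19 | benzyl 6-[2-(benzyloxy)-6-(1,3-dioxolan-2-yl)-4-methylphenoxy]-3-formyl-2-methoxybenzoate | COc1c(C=O)ccc(Oc2c(OCc3ccccc3)cc(C)cc2C2OCCO2)c1C(=O)OCc1ccccc1 | intermediate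
20 | 2-methylallylmagnesium chloride | CC(=C)C[Mg]Cl | starting material
21 | O-diisopinocampheylboryl derivative (borinate ester) of 22, (S) at the carbinol carbon, Ipc groups from (+)-α-pinene | COc1c([C@@H](OB([C@@H]4C[C@@H]5C[C@H]([C@H]4C)C5(C)C)[C@@H]4C[C@@H]5C[C@H]([C@H]4C)C5(C)C)CC(C)=C)ccc(Oc2c(OCc3ccccc3)cc(C)cc2C2OCCO2)c1C(=O)OCc1ccccc1 | intermediate
22 | benzyl 6-[2-(benzyloxy)-6-(1,3-dioxolan-2-yl)-4-methylphenoxy]-3-[(1S)-1-hydroxy-3-methylbut-3-en-1-yl]-2-methoxybenzoate | COc1c([C@@H](O)CC(C)=C)ccc(Oc2c(OCc3ccccc3)cc(C)cc2C2OCCO2)c1C(=O)OCc1ccccc1 | intermediate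
23 | benzyl 6-[2-(benzyloxy)-6-(1,3-dioxolan-2-yl)-4-methylphenoxy]-3-[(1S)-1-hydroxy-3-methylbutyl]-2-methoxybenzoate | COc1c([C@@H](O)CC(C)C)ccc(Oc2c(OCc3ccccc3)cc(C)cc2C2OCCO2)c1C(=O)OCc1ccccc1 | intermediate
24 | 6-[2-(1,3-dioxolan-2-yl)-6-hydroxy-4-methylphenoxy]-3-[(1S)-1-hydroxy-3-methylbutyl]-2-methoxybenzoic acid | COc1c([C@@H](O)CC(C)C)ccc(Oc2c(O)cc(C)cc2C2OCCO2)c1C(=O)O | intermediate
25 | tenellic acid B, 6-(2-formyl-6-hydroxy-4-methylphenoxy)-3-[(1S)-1-hydroxy-3-methylbutyl]-2-methoxybenzoic acid | COc1c([C@@H](O)CC(C)C)ccc(Oc2c(O)cc(C)cc2C=O)c1C(=O)O | target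

## Step count and risks

Total step count: 11 (steps 1–3 ring-A piece, steps 4–7 ring-B piece, steps 8–11 after union).
Longest linear sequence: 8 steps (steps 4–11, from creosol 10).

Three steps most likely to fail:

**Step 9** (enantioselectivity and conversion of the reagent-controlled methallylation on a crowded, ortho-substituted aldehyde). The fallback sets out from 19 and comes back to the route at 23, and it sets the stereocentre by ketone reduction instead. Plain addition of 2-methylallylmagnesium chloride 20 to 19 (THF, −78 °C) gives racemic benzyl 6-[2-(benzyloxy)-6-(1,3-dioxolan-2-yl)-4-methylphenoxy]-3-(1-hydroxy-3-methylbut-3-en-1-yl)-2-methoxybenzoate F2. Hydrogenation with Wilkinson's catalyst gives racemic benzyl 6-[2-(benzyloxy)-6-(1,3-dioxolan-2-yl)-4-methylphenoxy]-3-(1-hydroxy-3-methylbutyl)-2-methoxybenzoate F3. Dess–Martin oxidation (NaHCO3, CH2Cl2) gives the aryl isobutyl ketone benzyl 6-[2-(benzyloxy)-6-(1,3-dioxolan-2-yl)-4-methylphenoxy]-2-methoxy-3-(3-methylbutanoyl)benzoate F4. Corey–Bakshi–Shibata reduction with (R)-Me-CBS and BH3·SMe2 (THF, −20 °C, aryl as the large group) then returns the (S)-alcohol 23.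

**Step 11** (loss of the benzylic C–O bond or of the masked aldehyde during hydrogenolysis, and acid sensitivity in the final unmasking). The fallback sets out from 23 and comes back at 25, and it shields the carbinol first. Silylation (TBSCl, imidazole, DMAP, DMF, 40 °C) gives benzyl 6-[2-(benzyloxy)-6-(1,3-dioxolan-2-yl)-4-methylphenoxy]-3-[(1S)-1-{[tert-butyl(dimethyl)silyl]oxy}-3-methylbutyl]-2-methoxybenzoate F5. Hydrogenolysis (H2, Pd/C, EtOAc) gives 6-[2-(1,3-dioxolan-2-yl)-6-hydroxy-4-methylphenoxy]-3-[(1S)-1-{[tert-butyl(dimethyl)silyl]oxy}-3-methylbutyl]-2-methoxybenzoic acid F6. Aqueous HF in MeCN (0 °C → rt) then removes the silyl ether and the dioxolane together to give 25.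

**Step 6** (regioselectivity of the mono-benzylation of the catechol aldehyde). The fallback sets out from 15 and comes back at 17, and it replaces selective alkylation by selective dealkylation. Exhaustive benzylation (BnBr 8, K2CO3, DMF, 60 °C) gives 2,3-bis(benzyloxy)-5-methylbenzaldehyde F1. Chelation-controlled cleavage of the benzyl ether ortho to the formyl group with MgBr2·OEt2 (toluene/Et2O, reflux) then returns 17.

## Further compounds

F1 | step 6 | 2,3-bis(benzyloxy)-5-methylbenzaldehyde | Cc1cc(OCc2ccccc2)c(OCc2ccccc2)c(C=O)c1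
F2 | step 9 | racemic benzyl 6-[2-(benzyloxy)-6-(1,3-dioxolan-2-yl)-4-methylphenoxy]-3-(1-hydroxy-3-methylbut-3-en-1-yl)-2-methoxybenzoate | COc1c(C(O)CC(C)=C)ccc(Oc2c(OCc3ccccc3)cc(C)cc2C2OCCO2)c1C(=O)OCc1ccccc1
F3 | step 9 | racemic benzyl 6-[2-(benzyloxy)-6-(1,3-dioxolan-2-yl)-4-methylphenoxy]-3-(1-hydroxy-3-methylbutyl)-2-methoxybenzoate | COc1c(C(O)CC(C)C)ccc(Oc2c(OCc3ccccc3)cc(C)cc2C2OCCO2)c1C(=O)OCc1ccccc1
F4 | step 9 | benzyl 6-[2-(benzyloxy)-6-(1,3-dioxolan-2-yl)-4-methylphenoxy]-2-methoxy-3-(3-methylbutanoyl)benzoate | COc1c(C(=O)CC(C)C)ccc(Oc2c(OCc3ccccc3)cc(C)cc2C2OCCO2)c1C(=O)OCc1ccccc1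
F5 | step 11 | benzyl 6-[2-(benzyloxy)-6-(1,3-dioxolan-2-yl)-4-methylphenoxy]-3-[(1S)-1-{[tert-butyl(dimethyl)silyl]oxy}-3-methylbutyl]-2-methoxybenzoate | COc1c([C@@H](O[Si](C)(C)C(C)(C)C)CC(C)C)ccc(Oc2c(OCc3ccccc3)cc(C)cc2C2OCCO2)c1C(=O)OCc1ccccc1
F6 | step 11 | 6-[2-(1,3-dioxolan-2-yl)-6-hydroxy-4-methylphenoxy]-3-[(1S)-1-{[tert-butyl(dimethyl)silyl]oxy}-3-methylbutyl]-2-methoxybenzoic acid | COc1c([C@@H](O[Si](C)(C)C(C)(C)C)CC(C)C)ccc(Oc2c(O)cc(C)cc2C2OCCO2)c1C(=O)O
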